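**Strategy.** The route rests on the C5–C6 σ-bond between the two E-olefins of the hepta-4,6-dien-3-one arm on C1 of ring A. It is made last: the 1-ethynyl bis-epoxy decalin 26 is syn-hydrostannylated and the resulting E-vinylstannane is coupled in the same flask (Stille) with the unprotected β-iodoenone 31. This fixes the C6=C7 geometry and delivers the target without protecting groups. The decalin comes from an auxiliary-controlled intramolecular Diels–Alder reaction of a pentaenoyl imide whose butenyl terminus is masked as a vinyl iodide, so both ring olefins can be epoxidised before the butenyl olefin exists. (E)-3-Iodo-2-methylpropenal serves both termini.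

Key step: step 23

Remark: decalin atoms are numbered C1–C8a (C1 carries the dienone arm, C2 the butenyl group), β is the face of H-8a and α the face of H-4a; the arm is numbered as 1-hydroxyhepta-4,6-dien-3-one with C7 on decalin C1; absolute configurations are those of the SMILES strings; the L-fructose-derived ketone catalyst of step 16 is taken as purchasable.

Step 1
Reactants: 1 prop-2-yn-1-ol
Product: 3 (E)-3-iodo-2-methylprop-2-en-1-ol, via alkenylalane 2 (not isolated)
Conditions: AlMe3 (3 equiv), Cp2ZrCl2 (0.3 equiv), CH2Cl2, 0 °C to rt; then I2, THF, −30 °C; aq. K2CO3 work-up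
Reagents that add atoms: trimethylaluminium C[Al](C)C; iodine II
Why: Zirconium-catalysed carboalumination (Negishi) adds methyl and aluminium syn across the alkyne with methyl on the internal carbon, and iodinolysis of the C–Al bond with retention should give the E-iodoalkene.

Step 2
Reactants: 3 (E)-3-iodo-2-methylprop-2-en-1-ol
Product: 4 (E)-3-iodo-2-methylprop-2-enal
Conditions: MnO2, CH2Cl2, rt
Reagents that add atoms: none
Why: MnO2 oxidises the allylic alcohol under neutral conditions without touching the vinyl iodide or the olefin geometry (allylic oxidation).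

Step 3
Reactants: 4 (E)-3-iodo-2-methylprop-2-enal; 5 ethyl 2-(triphenyl-λ5-phosphanylidene)propanoate
Product: 6 ethyl (2E,4E)-5-iodo-2,4-dimethylpenta-2,4-dienoate
Conditions: CH2Cl2, rt
Reagents that add atoms: none
Why: Wittig olefination with the stabilised α-methyl ylide is E-selective and should extend 4 to the (2E,4E)-dienoate.

Step 4
Reactants: 6 ethyl (2E,4E)-5-iodo-2,4-dimethylpenta-2,4-dienoate
Product: 7 (2E,4E)-5-iodo-2,4-dimethylpenta-2,4-dien-1-ol
Conditions: i-Bu2AlH (2.2 equiv), CH2Cl2, −78 °C; aq. KNaC4H4O6 work-up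
Reagents that add atoms: none
Why: i-Bu2AlH reduces the conjugated ester to the allylic alcohol by 1,2-hydride delivery without reducing the vinyl iodide.

Step 5
Reactants: 7 (2E,4E)-5-iodo-2,4-dimethylpenta-2,4-dien-1-ol
Product: 8 (1E,3E)-5-bromo-1-iodo-2,4-dimethylpenta-1,3-diene
Conditions: CBr4, PPh3, CH2Cl2, 0 °C
Reagents that add atoms: carbon tetrabromide BrC(Br)(Br)Br
Why: Appel bromination converts the primary dienylic alcohol into the bromide by SN2 displacement of the alkoxyphosphonium ion under neutral conditions.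

Step 6
Reactants: 8 (1E,3E)-5-bromo-1-iodo-2,4-dimethylpenta-1,3-diene
Product: 9 diethyl [(2E,4E)-5-iodo-2,4-dimethylpenta-2,4-dien-1-yl]phosphonate
Conditions: P(OEt)3, neat, 90 °C
Reagents that add atoms: triethyl phosphite CCOP(OCC)OCC
Why: Michaelis–Arbuzov reaction of the primary allylic bromide should give the dienylphosphonate with both olefin geometries intact.

Step 7
Reactants: 10 4-methylanisole
Product: 11 1-methoxy-4-methylcyclohexa-1,4-diene
Conditions: Li, NH3 (l), t-BuOH, THF, −78 to −33 °C
Reagents that add atoms: none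
Why: Birch reduction of the para-disubstituted anisole leaves the two donor-bearing carbons sp2 and should give the 1,4-diene whose ring later fixes the Z geometry of the tether olefin.

Step 8
Reactants: 11 1-methoxy-4-methylcyclohexa-1,4-diene
Product: 13 methyl (3Z)-4-methyl-6-oxohex-3-enoate, via methoxy hydroperoxide 12 (not isolated)
Conditions: O3 (1 equiv), CH2Cl2/MeOH, −78 °C; then Me2S, −78 °C to rt
Reagents that add atoms: ozone [O-][O+]=O
Why: Ozone cleaves the electron-rich enol-ether olefin much faster than the trialkyl olefin (chemoselective ozonolysis), so reductive work-up should give the open-chain Z-olefin with its ends differentiated as methyl ester and aldehyde.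

Step 9
Reactants: 9 diethyl [(2E,4E)-5-iodo-2,4-dimethylpenta-2,4-dien-1-yl]phosphonate; 13 methyl (3Z)-4-methyl-6-oxohex-3-enoate
Product: 14 methyl (3Z,6E,8E,10E)-11-iodo-4,8,10-trimethylundeca-3,6,8,10-tetraenoate
Conditions: 9, LiN(SiMe3)2, THF, −78 °C; then 13, −78 to 0 °C
Reagents that add atoms: none
Why: Horner–Wadsworth–Emmons reaction of the preformed allylic phosphonate anion with the aldehyde should form the C6=C7 olefin E-selectively and complete the (E,E)-diene with its iodovinyl terminus.

Step 10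
Reactants: 14 methyl (3Z,6E,8E,10E)-11-iodo-4,8,10-trimethylundeca-3,6,8,10-tetraenoate
Product: 15 (3Z,6E,8E,10E)-11-iodo-4,8,10-trimethylundeca-3,6,8,10-tetraenal
Conditions: i-Bu2AlH (1.05 equiv), CH2Cl2, −78 °C; MeOH, then aq. KNaC4H4O6
Reagents that add atoms: none
Why: At −78 °C the aluminium hemiacetal formed by one hydride addition survives until work-up, so the β,γ-unsaturated aldehyde should be released without over-reduction (partial ester reduction).

Step 11
Reactants: 16 (R)-4-benzyloxazolidin-2-one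
Product: 17 (R)-4-benzyl-3-(bromoacetyl)oxazolidin-2-one
Conditions: n-BuLi, THF, −78 °C; then BrCH2COBr
Reagents that add atoms: bromoacetyl bromide BrCC(Br)=O
Why: N-Acylation of the lithiated oxazolidinone by the acid bromide is faster than displacement of the α-bromide.

Step 12
Reactants: 17 (R)-4-benzyl-3-(bromoacetyl)oxazolidin-2-one
Product: 19 (R)-4-benzyl-3-[(triphenyl-λ5-phosphanylidene)acetyl]oxazolidin-2-one, via phosphonium bromide 18 (not isolated)
Conditions: PPh3, toluene, rt; then aq. NaOH (1 M), CH2Cl2, 0 °C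
Reagents that add atoms: triphenylphosphine c1ccc(cc1)P(c1ccccc1)c1ccccc1
Why: SN2 quaternisation of PPh3 by the α-bromo imide and deprotonation of the acidic phosphonium salt should give the imide-stabilised Wittig ylide.

Step 13
Reactants: 15 (3Z,6E,8E,10E)-11-iodo-4,8,10-trimethylundeca-3,6,8,10-tetraenal; 19 (R)-4-benzyl-3-[(triphenyl-λ5-phosphanylidene)acetyl]oxazolidin-2-one
Product: 20 (R)-4-benzyl-3-[(2E,5Z,8E,10E,12E)-13-iodo-6,10,12-trimethyltrideca-2,5,8,10,12-pentaenoyl]oxazolidin-2-one
Conditions: CH2Cl2, rt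
Reagents that add atoms: none
Why: The stabilised ylide reacts E-selectively under neutral conditions (Wittig), so the β,γ-unsaturated aldehyde is not isomerised and the enoyl imide dienophile is installed together with the chiral auxiliary.

Step 14
Reactants: 20 (R)-4-benzyl-3-[(2E,5Z,8E,10E,12E)-13-iodo-6,10,12-trimethyltrideca-2,5,8,10,12-pentaenoyl]oxazolidin-2-one
Product: 21 (R)-4-benzyl-3-{[2β-((E)-1-iodoprop-1-en-2-yl)-3,6-dimethyl-1,2,4aα,5,8,8aβ-hexahydronaphthalen-1β-yl]carbonyl}oxazolidin-2-one
Conditions: Me2AlCl (1.5 equiv), CH2Cl2, −30 to −10 °C; aq. HCl quench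
Reagents that add atoms: none
Why: Me2AlCl chelates both imide carbonyls and locks the enoyl group s-cis, the benzyl group of the (R)-auxiliary blocks the Si face of the α-carbon, and the endo, chair-like intramolecular Diels–Alder transition state of the (E)-dienophile and (E,E)-diene should give the trans-fused decalin with the C1 and C2 substituents cis, setting C1, C2, C4a and C8a at once.

Step 15
Reactants: 21 the imide of step 14
Product: 22 [2β-((E)-1-iodoprop-1-en-2-yl)-3,6-dimethyl-1,2,4aα,5,8,8aβ-hexahydronaphthalen-1β-yl]methanol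
Conditions: LiBH4, MeOH (1 equiv), THF, 0 °C
Reagents that add atoms: none
Why: LiBH4 reduces the exocyclic imide carbonyl to the primary alcohol and releases the auxiliary without touching the vinyl iodide or the olefins (reductive auxiliary cleavage).

Step 16
Reactants: 22 the dienyl alcohol of step 15
Product: 23 [3α,4α:6α,7α-diepoxy-2β-((E)-1-iodoprop-1-en-2-yl)-3,6-dimethyl-trans-decahydronaphthalen-1β-yl]methanol
Conditions: L-fructose-derived ketone catalyst (1,2:4,5-di-O-isopropylidene-β-L-erythro-2,3-hexodiulo-2,6-pyranose, 0.6 equiv), KHSO5 (as Oxone), K2CO3, Bu4NHSO4, MeCN/CH2(OMe)2, aq. Na2B4O7 buffer with Na2H2EDTA, 0 °C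
Reagents that add atoms: potassium peroxymonosulfate [K+].[O-]S(=O)(=O)OO
Why: The chiral dioxirane (Shi epoxidation, spiro transition state) should epoxidise both trisubstituted ring olefins on the α-face, at ring B (faces nearly equivalent) by the choice of ketone enantiomer and at ring A in the same sense reinforced by the axial C2 substituent that blocks the β-face, while the iodine-bearing olefin is too electron-poor to react.

Step 17
Reactants: 23 the bis-epoxy vinyl iodide of step 16
Product: 24 [2β-((E)-but-2-en-2-yl)-3α,4α:6α,7α-diepoxy-3,6-dimethyl-trans-decahydronaphthalen-1β-yl]methanol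
Conditions: trimethylboroxine, PdCl2(dppf) (5 mol %), Cs2CO3, 1,4-dioxane/H2O, 80 °C
Reagents that add atoms: trimethylboroxine CB1OB(C)OB(C)O1
Why: Suzuki–Miyaura coupling replaces iodine by methyl with retention of olefin geometry, which should unveil the (E)-but-2-en-2-yl group only after both epoxides are in place; the base-stable trisubstituted epoxides and the free alcohol are tolerated.

Step 18
Reactants: 24 the bis-epoxy alcohol of step 17
Product: 25 2β-((E)-but-2-en-2-yl)-3α,4α:6α,7α-diepoxy-3,6-dimethyl-trans-decahydronaphthalene-1β-carbaldehyde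
Conditions: Dess–Martin periodinane, NaHCO3, CH2Cl2, 0 °C to rt
Reagents that add atoms: none
Why: Dess–Martin oxidation under buffered, non-acidic conditions should give the aldehyde without opening the epoxides or epimerising C1.

Step 19
Reactants: 25 the aldehyde of step 18
Product: 26 2β-((E)-but-2-en-2-yl)-3α,4α:6α,7α-diepoxy-1β-ethynyl-3,6-dimethyl-trans-decahydronaphthalene
Conditions: dimethyl (1-diazo-2-oxopropyl)phosphonate, K2CO3, MeOH, 0 °C to rt
Reagents that add atoms: dimethyl (1-diazo-2-oxopropyl)phosphonate COP(=O)(OC)C(=[N+]=[N-])C(C)=O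
Why: Ohira–Bestmann (Seyferth–Gilbert) homologation converts the aldehyde into the terminal alkyne by a vinylidene 1,2-shift under mild carbonate conditions that leave the epoxides intact, and the brief cold treatment should not epimerise C1, whose substituent is already equatorial.

Step 20
Reactants: 27 (S)-4-benzyl-3-propanoyloxazolidin-2-one; 4 (E)-3-iodo-2-methylprop-2-enal
Product: 29 (S)-4-benzyl-3-[(2S,3S,4E)-3-hydroxy-5-iodo-2,4-dimethylpent-4-enoyl]oxazolidin-2-one, via boron enolate 28 (not isolated)
Conditions: Bu2BOTf, i-Pr2NEt, CH2Cl2, −78 to 0 °C; then 4, −78 to 0 °C; pH 7 buffer, MeOH, H2O2 work-up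
Reagents that add atoms: none
Why: The Z-boron enolate reacts through a Zimmerman–Traxler chair on the face opposite the benzyl group of the (S)-auxiliary (Evans syn aldol), which should set the methyl-bearing centre as 2S (it becomes C2 (R) of the target arm) and a syn carbinol that is oxidised later.

Step 21
Reactants: 29 the aldol adduct of step 20
Product: 30 (2R,3S,4E)-5-iodo-2,4-dimethylpent-4-ene-1,3-diol
Conditions: LiBH4, MeOH (1 equiv), Et2O, 0 °C
Reagents that add atoms: none
Why: Reductive cleavage of the imide gives the 1,3-diol and releases the auxiliary without epimerising the methyl-bearing centre.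

Step 22
Reactants: 30 (2R,3S,4E)-5-iodo-2,4-dimethylpent-4-ene-1,3-diol
Product: 31 (1E,4R)-5-hydroxy-1-iodo-2,4-dimethylpent-1-en-3-one
Conditions: MnO2, CH2Cl2, rt
Reagents that add atoms: none
Why: MnO2 oxidises only the allylic secondary alcohol, so the saturated primary alcohol survives and the neutral conditions should preserve the stereocentre that is now α to the ketone (chemoselective allylic oxidation).

Step 23
Reactants: 26 the ethynyl bis-epoxy decalin of step 19; 31 (1E,4R)-5-hydroxy-1-iodo-2,4-dimethylpent-1-en-3-one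
Product: 33 (2R,4E,6E)-7-[2β-((E)-but-2-en-2-yl)-3α,4α:6α,7α-diepoxy-3,6-dimethyl-trans-decahydronaphthalen-1β-yl]-1-hydroxy-2,4-dimethylhepta-4,6-dien-3-one (CNP0153873.4), via vinylstannane 32 (not isolated)
Conditions: Bu3SnH (1.1 equiv), PdCl2(PPh3)2 (5 mol %), THF, 0 °C to rt; then 31, Pd2(dba)3, AsPh3, CuI (cat.), DMF, rt to 40 °C
Reagents that add atoms: none
Why: Zerovalent palladium (formed from PdCl2(PPh3)2 and Bu3SnH) adds Sn–H syn across the terminal alkyne with tin on the terminal carbon to give E-vinylstannane 32; oxidative addition of β-iodoenone 31, tin-to-palladium transmetalation assisted by CuI and reductive elimination then form the C5–C6 bond with retention of both olefin geometries. The closest known reaction type is the one-pot palladium-catalysed hydrostannation/Stille diene synthesis. No ring is closed and no sp3 stereocentre is created; the only new stereo-element, the E C6=C7 olefin, follows from the syn addition. The step needs terminal regioselectivity in the hydrostannation, which the branched, ring-bound C1 next to the alkyne should secure, and chemoselectivity, which the neutral conditions provide, since the epoxides, the free primary alcohol and the epimerisable C2 centre next to the ketone are not addressed. Excess tin hydride is dimerised by palladium before 31 is added, so the iodoenone should not be reduced.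

**Compound list**

1 | prop-2-yn-1-ol | C#CCO | starting material
2 | alkenylalane: dimethylaluminium alkoxide of (E)-3-(dimethylalumanyl)-2-methylprop-2-en-1-ol | C[Al](C)OC/C(C)=C/[Al](C)C | intermediate
3 | (E)-3-iodo-2-methylprop-2-en-1-ol | OC/C(C)=C/I | intermediate
4 | (E)-3-iodo-2-methylprop-2-enal | O=C/C(C)=C/I | intermediate
5 | ethyl 2-(triphenyl-λ5-phosphanylidene)propanoate | CCOC(=O)C(C)=P(c1ccccc1)(c1ccccc1)c1ccccc1 | starting material
6 | ethyl (2E,4E)-5-iodo-2,4-dimethylpenta-2,4-dienoate | CCOC(=O)/C(C)=C/C(C)=C/I | intermediate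
7 | (2E,4E)-5-iodo-2,4-dimethylpenta-2,4-dien-1-ol | OC/C(C)=C/C(C)=C/I | intermediate
8 | (1E,3E)-5-bromo-1-iodo-2,4-dimethylpenta-1,3-diene | BrC/C(C)=C/C(C)=C/I | intermediate
9 | diethyl [(2E,4E)-5-iodo-2,4-dimethylpenta-2,4-dien-1-yl]phosphonate | CCOP(=O)(OCC)C/C(C)=C/C(C)=C/I | intermediate
10 | 4-methylanisole | COc1ccc(C)cc1 | starting material
11 | 1-methoxy-4-methylcyclohexa-1,4-diene | COC1=CCC(C)=CC1 | intermediate
12 | methyl (3Z)-6-hydroperoxy-6-methoxy-4-methylhex-3-enoate | COC(=O)C/C=C(C)\CC(OC)OO | intermediate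
13 | methyl (3Z)-4-methyl-6-oxohex-3-enoate | COC(=O)C/C=C(C)\CC=O | intermediate
14 | methyl (3Z,6E,8E,10E)-11-iodo-4,8,10-trimethylundeca-3,6,8,10-tetraenoate | COC(=O)C/C=C(C)\C/C=C/C(C)=C/C(C)=C/I | intermediate
15 | (3Z,6E,8E,10E)-11-iodo-4,8,10-trimethylundeca-3,6,8,10-tetraenal | O=CC/C=C(C)\C/C=C/C(C)=C/C(C)=C/I | intermediate
16 | (R)-4-benzyloxazolidin-2-one | O=C1N[C@H](Cc2ccccc2)CO1 | starting material
17 | (R)-4-benzyl-3-(bromoacetyl)oxazolidin-2-one | O=C(CBr)N1[C@H](Cc2ccccc2)COC1=O | intermediate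
18 | {2-[(R)-4-benzyl-2-oxooxazolidin-3-yl]-2-oxoethyl}triphenylphosphonium bromide | O=C(C[P+](c1ccccc1)(c1ccccc1)c1ccccc1)N1[C@H](Cc2ccccc2)COC1=O.[Br-] | intermediate
19 | (R)-4-benzyl-3-[(triphenyl-λ5-phosphanylidene)acetyl]oxazolidin-2-one | O=C(C=P(c1ccccc1)(c1ccccc1)c1ccccc1)N1[C@H](Cc2ccccc2)COC1=O | intermediate
20 | (R)-4-benzyl-3-[(2E,5Z,8E,10E,12E)-13-iodo-6,10,12-trimethyltrideca-2,5,8,10,12-pentaenoyl]oxazolidin-2-one | O=C(/C=C/C/C=C(C)\C/C=C/C(C)=C/C(C)=C/I)N1[C@H](Cc2ccccc2)COC1=O | intermediate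
21 | (R)-4-benzyl-3-{[2β-((E)-1-iodoprop-1-en-2-yl)-3,6-dimethyl-1,2,4aα,5,8,8aβ-hexahydronaphthalen-1β-yl]carbonyl}oxazolidin-2-one (trans-fused) | I/C=C(\C)[C@H]1[C@@H](C(=O)N2[C@H](Cc3ccccc3)COC2=O)[C@@H]2CC=C(C)C[C@H]2C=C1C | intermediate
22 | [2β-((E)-1-iodoprop-1-en-2-yl)-3,6-dimethyl-1,2,4aα,5,8,8aβ-hexahydronaphthalen-1β-yl]methanol | I/C=C(\C)[C@H]1[C@@H](CO)[C@@H]2CC=C(C)C[C@H]2C=C1C | intermediate
23 | [3α,4α:6α,7α-diepoxy-2β-((E)-1-iodoprop-1-en-2-yl)-3,6-dimethyl-trans-decahydronaphthalen-1β-yl]methanol | I/C=C(\C)[C@H]1[C@@H](CO)[C@@H]2C[C@@H]3O[C@]3(C)C[C@H]2[C@@H]2O[C@@]21C | intermediate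
24 | [2β-((E)-but-2-en-2-yl)-3α,4α:6α,7α-diepoxy-3,6-dimethyl-trans-decahydronaphthalen-1β-yl]methanol | C/C=C(\C)[C@H]1[C@@H](CO)[C@@H]2C[C@@H]3O[C@]3(C)C[C@H]2[C@@H]2O[C@@]21C | intermediate
25 | 2β-((E)-but-2-en-2-yl)-3α,4α:6α,7α-diepoxy-3,6-dimethyl-trans-decahydronaphthalene-1β-carbaldehyde | C/C=C(\C)[C@H]1[C@@H](C=O)[C@@H]2C[C@@H]3O[C@]3(C)C[C@H]2[C@@H]2O[C@@]21C | intermediate
26 | 2β-((E)-but-2-en-2-yl)-3α,4α:6α,7α-diepoxy-1β-ethynyl-3,6-dimethyl-trans-decahydronaphthalene | C/C=C(\C)[C@H]1[C@@H](C#C)[C@@H]2C[C@@H]3O[C@]3(C)C[C@H]2[C@@H]2O[C@@]21C | intermediate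
27 | (S)-4-benzyl-3-propanoyloxazolidin-2-one | CCC(=O)N1[C@@H](Cc2ccccc2)COC1=O | starting material
28 | (Z)-dibutylboron enolate of 27 | CCCCB(CCCC)O/C(=C\C)N1[C@@H](Cc2ccccc2)COC1=O | intermediate
29 | (S)-4-benzyl-3-[(2S,3S,4E)-3-hydroxy-5-iodo-2,4-dimethylpent-4-enoyl]oxazolidin-2-one | O=C([C@@H](C)[C@H](O)/C(C)=C/I)N1[C@@H](Cc2ccccc2)COC1=O | intermediate
30 | (2R,3S,4E)-5-iodo-2,4-dimethylpent-4-ene-1,3-diol | OC[C@@H](C)[C@H](O)/C(C)=C/I | intermediate
31 | (1E,4R)-5-hydroxy-1-iodo-2,4-dimethylpent-1-en-3-one | I/C=C(\C)C(=O)[C@H](C)CO | intermediate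
32 | tributyl{(E)-2-[2β-((E)-but-2-en-2-yl)-3α,4α:6α,7α-diepoxy-3,6-dimethyl-trans-decahydronaphthalen-1β-yl]ethenyl}stannane | C/C=C(\C)[C@H]1[C@@H](/C=C/[Sn](CCCC)(CCCC)CCCC)[C@@H]2C[C@@H]3O[C@]3(C)C[C@H]2[C@@H]2O[C@@]21C | intermediate
33 | (2R,4E,6E)-7-[2β-((E)-but-2-en-2-yl)-3α,4α:6α,7α-diepoxy-3,6-dimethyl-trans-decahydronaphthalen-1β-yl]-1-hydroxy-2,4-dimethylhepta-4,6-dien-3-one (CNP0153873.4) | C/C=C(\C)[C@H]1[C@@H](/C=C/C=C(\C)C(=O)[C@H](C)CO)[C@@H]2C[C@@H]3O[C@]3(C)C[C@H]2[C@@H]2O[C@@]21C | target

**Step count and risks**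

Total step count: 23. Longest linear sequence: 16 steps (steps 1–6, 9, 10, 13–19, 23).

Steps most likely to fail:

Step 16. What may go wrong is weak reagent control of the facial selectivity at the ring-B olefin, whose two faces are nearly equivalent, and slow oxidation of the hindered ring-A olefin by the bulky dioxirane. The fallback replaces reagent control by stereoelectronic substrate control. Starting from 22, N-bromosuccinimide in aqueous 1,2-dimethoxyethane at −10 °C should convert the more accessible ring-B olefin into the Markovnikov, trans-diaxial [7β-bromo-6α-hydroxy-2β-((E)-1-iodoprop-1-en-2-yl)-3,6-dimethyl-1,2,4aα,5,6,7,8,8aβ-octahydronaphthalen-1β-yl]methanol, bromohydrin F1, because water opens the bromonium ion at the tertiary C6 in the axial sense (Fürst–Plattner rule). mCPBA with NaHCO3 in CH2Cl2 then epoxidises the ring-A olefin from its open α-face to give the bromohydrin epoxide F2. K2CO3 in MeOH closes the 6α,7α-epoxide by intramolecular SN2 displacement of the axial bromide, and the route is rejoined at 23.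

Step 14. What may go wrong is Lewis-acid-induced decomposition (protonation or cationic cyclisation) of the skipped pentaene and erosion of facial control. The fallback avoids any Lewis acid. Starting from aldehyde 15, Wittig reaction with (triphenyl-λ5-phosphanylidene)acetaldehyde in toluene gives the pentaenal F3. Iminium-ion catalysis with a chiral 5-benzyl-2-tert-butyl-3-methylimidazolidin-4-one triflate salt (the enantiomer that leaves the Re face of C2 open; MeCN/H2O, 0 °C) should effect the endo intramolecular Diels–Alder reaction to give the decalin carbaldehyde F4. NaBH4 in MeOH reduces it, and the route is rejoined at 22.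

Step 23. What may go wrong is loss of regiocontrol in the hydrostannation (tin delivered to the internal carbon) and reduction of the iodoenone by residual tin hydride. The fallback fixes the regiochemistry by olefination and inverts the coupling polarity. Starting from aldehyde 25, Takai iodo-olefination (CrCl2, CHI3, THF, 0 °C) gives the (E)-vinyl iodide F5. Iodide 31 is converted with Me3SnSnMe3 and Pd(PPh3)4 in toluene into the (E)-β-stannyl enone F6. Stille coupling of F5 with F6 (Pd2(dba)3, AsPh3, CuI, DMF, rt) rejoins the route at 33.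

Further compounds
F1 | step 16 | [7β-bromo-6α-hydroxy-2β-((E)-1-iodoprop-1-en-2-yl)-3,6-dimethyl-1,2,4aα,5,6,7,8,8aβ-octahydronaphthalen-1β-yl]methanol | I/C=C(\C)[C@H]1[C@@H](CO)[C@@H]2C[C@@H](Br)[C@](C)(O)C[C@H]2C=C1C
F2 | step 16 | [7β-bromo-3α,4α-epoxy-6α-hydroxy-2β-((E)-1-iodoprop-1-en-2-yl)-3,6-dimethyl-trans-decahydronaphthalen-1β-yl]methanol | I/C=C(\C)[C@H]1[C@@H](CO)[C@@H]2C[C@@H](Br)[C@](C)(O)C[C@H]2[C@@H]2O[C@@]21C
F3 | step 14 | (2E,5Z,8E,10E,12E)-13-iodo-6,10,12-trimethyltrideca-2,5,8,10,12-pentaenal | O=C/C=C/C/C=C(C)\C/C=C/C(C)=C/C(C)=C/I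
F4 | step 14 | 2β-((E)-1-iodoprop-1-en-2-yl)-3,6-dimethyl-1,2,4aα,5,8,8aβ-hexahydronaphthalene-1β-carbaldehyde | I/C=C(\C)[C@H]1[C@@H](C=O)[C@@H]2CC=C(C)C[C@H]2C=C1C
F5 | step 23 | 2β-((E)-but-2-en-2-yl)-3α,4α:6α,7α-diepoxy-1β-((E)-2-iodoethenyl)-3,6-dimethyl-trans-decahydronaphthalene | C/C=C(\C)[C@H]1[C@@H](/C=C/I)[C@@H]2C[C@@H]3O[C@]3(C)C[C@H]2[C@@H]2O[C@@]21C
F6 | step 23 | (1E,4R)-5-hydroxy-2,4-dimethyl-1-(trimethylstannyl)pent-1-en-3-one | C[Sn](C)(C)/C=C(\C)C(=O)[C@H](C)CO
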